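**Plan**

1. Numbering: the cage is a bicyclo[3.3.1]nonane-2,4,9-trione (C1 benzoyl, C3 spiro carbon, C5 geranyl, C8 = CMe2) whose C7 is tied through C10H2 to the cyclopentane CH (C11) next to C3.
2. Cuts, last bond first: C5–C6 together with C7–C10 (radical cascade); C11–CMe2 of the cyclopentane (5-exo-dig radical closure); C1–C8 (Claisen rearrangement); C5–S and C5–geranyl; C4–C5 and C1–C2 of the trione ring (diketone dianion acylation, Claisen condensation).
3. Forward order of rings: temporary δ-lactone → cyclohexanetrione → spiro-cyclopentane → the six- and seven-membered rings of the homoadamantane cage in one operation.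
4. Enabling feature: C5 lies between the C4 and C9 carbonyls and gives a 1,3-dicarbonyl radical; a vinyl group (C7=C6) hangs from C8 on C1 and an exocyclic methylene (C10=C11) sits on the spiro ring at C3. The C5 radical closes ring C5–C6–C7–C8–C1–C9 at C6, and the C7 radical, held over C3, closes ring C7–C10–C11–C3–C2–C1–C8 at C10.
5. Stereochemistry: C3 from a catalytic asymmetric alkynylation; C1 relative to C3 in the Claisen rearrangement; C5 and C7 from the cage geometry; C11 from hydrogen-atom transfer to the open face of the tertiary radical.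

Key step: step 10

Remark: enolised polyketones are written as one tautomer, and the sulfur-bearing carbon of 11–16 is drawn as the epimer expected to predominate; either epimer serves, because this centre becomes a planar radical in step 10.

Step 1
Reactants: 1 dimethyl malonate; 2 prenyl bromide (1-bromo-3-methylbut-2-ene)
Product: 3 dimethyl 2-(3-methylbut-2-en-1-yl)malonate
Conditions: NaH, THF, 0 °C to rt (malonate in excess)
Reagents that add atoms: none
Why: Malonic ester alkylation: the sodium enolate displaces the primary allylic bromide (SN2), an excess of malonate suppresses dialkylation, and no stereocentre is formed.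

Step 2
Reactants: 3 dimethyl 2-(3-methylbut-2-en-1-yl)malonate
Product: 4 methyl 6,6-dimethyl-2-oxooxane-3-carboxylate (racemic)
Conditions: 88% aq. HCO2H, 60 °C
Reagents that add atoms: water, O
Why: Acid-mediated lactonisation of a γ,δ-unsaturated ester: Markovnikov protonation of the trisubstituted alkene gives the tertiary cation, which an ester carbonyl oxygen captures to close the δ-lactone with loss of methanol; the remaining α-CH is epimerisable, so no stereocentre needs control.

Step 3
Reactants: 4 methyl 6,6-dimethyl-2-oxooxane-3-carboxylate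
Product: 5 methyl (3R)-6,6-dimethyl-2-oxo-3-[(trimethylsilyl)ethynyl]oxane-3-carboxylate
Conditions: TMS-EBX, Cs2CO3, C2-symmetric spiro-binaphthyl quaternary ammonium bromide (5 mol%), PhMe, −40 °C
Reagents that add atoms: 1-[(trimethylsilyl)ethynyl]-1,2-benziodoxol-3(1H)-one (TMS-EBX), C[Si](C)(C)C#CI1OC(=O)c2ccccc12
Why: Electrophilic α-alkynylation of the lactone ester enolate with an ethynylbenziodoxolone under chiral phase-transfer catalysis should create the quaternary centre (the future C3) as the (R)-isomer, because the enolate reacts as a tight ion pair with the chiral ammonium ion, which shields one enolate face (catalyst antipode chosen accordingly); the silyl group stays on the alkyne.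

Step 4
Reactants: 5 methyl (3R)-6,6-dimethyl-2-oxo-3-[(trimethylsilyl)ethynyl]oxane-3-carboxylate; 6 1-phenylbutane-1,3-dione (benzoylacetone)
Product: 8 (4S)-2-benzoyl-4-ethynyl-3,5-dihydroxy-4-(3-hydroxy-3-methylbutyl)cyclohexa-2,5-dien-1-one, via open-chain triketo ester 7 (not isolated)
Conditions: 6, LDA (3.2 equiv), THF, 0 °C; 5, −78 to 0 °C; then NaOMe, MeOH, 50 °C; cold dil. HCl (pH 4)
Reagents that add atoms: none
Why: 1,3-Diketone dianion acylation followed by Claisen (Dieckmann-type) condensation: the terminal carbanion of the benzoylacetone dianion should open the δ-lactone, which is far more electrophilic than the methyl ester (this fixes which carbonyl becomes C4 and so carries the configuration of 5 into C3), and methoxide then closes the benzoyl-flanked carbon onto the methyl ester to give the enolised acyl cyclohexanetrione while cleaving the C–Si bond.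

Step 5
Reactants: 8 (4S)-2-benzoyl-4-ethynyl-3,5-dihydroxy-4-(3-hydroxy-3-methylbutyl)cyclohexa-2,5-dien-1-one; 9 geranyl bromide ((2E)-1-bromo-3,7-dimethylocta-2,6-diene)
Product: 10 (4S)-2-benzoyl-6-[(2E)-3,7-dimethylocta-2,6-dien-1-yl]-4-ethynyl-3,5-dihydroxy-4-(3-hydroxy-3-methylbutyl)cyclohexa-2,5-dien-1-one
Conditions: NaOMe (2 equiv), MeOH, −10 °C
Reagents that add atoms: none
Why: C-Alkylation (SN2) of the dianion of the dearomatised acylphloroglucinol-type trione at its only free ring carbon C5, the acyl-bearing C1 and the oxygens being less nucleophilic; C5 stays enolised, so no stereocentre arises.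

Step 6
Reactants: 10 (4S)-2-benzoyl-6-[(2E)-3,7-dimethylocta-2,6-dien-1-yl]-4-ethynyl-3,5-dihydroxy-4-(3-hydroxy-3-methylbutyl)cyclohexa-2,5-dien-1-one
Product: 11 4-benzoyl-2-[(2E)-3,7-dimethylocta-2,6-dien-1-yl]-6-ethynyl-5-hydroxy-6-(3-hydroxy-3-methylbutyl)-2-(phenylsulfanyl)cyclohex-4-ene-1,3-dione (PhS cis to ethynyl)
Conditions: N-(phenylthio)succinimide, Et3N (cat.), CH2Cl2, −20 °C
Reagents that add atoms: N-(phenylthio)succinimide, O=C1CCC(=O)N1Sc1ccccc1
Why: Electrophilic α-sulfenylation of the C4/C9 diketone enol at C5 should make C5 quaternary, which blocks enolisation toward C5 (a free enol there would later allow a Cope shift of the dimethylallyl group from C1 to C5) and installs the radical leaving group; sulfur should enter on the face of the slim ethynyl group at C3, though the configuration of this temporary centre does not matter.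

Step 7
Reactants: 11 4-benzoyl-2-[(2E)-3,7-dimethylocta-2,6-dien-1-yl]-6-ethynyl-5-hydroxy-6-(3-hydroxy-3-methylbutyl)-2-(phenylsulfanyl)cyclohex-4-ene-1,3-dione; 12 prenol (3-methylbut-2-en-1-ol)
Product: 14 2-benzoyl-4-[(2E)-3,7-dimethylocta-2,6-dien-1-yl]-6-ethynyl-6-(3-hydroxy-3-methylbutyl)-2-(2-methylbut-3-en-2-yl)-4-(phenylsulfanyl)cyclohexane-1,3,5-trione (dimethylallyl group cis to ethynyl), via O-prenyl enol ether 13 (not isolated)
Conditions: PPh3, DIAD, THF, 0 °C; then PhMe, 90 °C
Reagents that add atoms: none
Why: Mitsunobu O-alkylation of the acidic triketone enol followed by Claisen [3,3] rearrangement: every O-prenyl regioisomer can deliver the allyl unit only to C1 because C3 and C5 are quaternary, and the new axial C1–CMe2 bond should form on the ring face where its syn-axial neighbour at C3 is the linear ethynyl group and not a CH2 group, which places the 1,1-dimethylallyl group cis to ethynyl.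

Step 8
Reactants: 14 2-benzoyl-4-[(2E)-3,7-dimethylocta-2,6-dien-1-yl]-6-ethynyl-6-(3-hydroxy-3-methylbutyl)-2-(2-methylbut-3-en-2-yl)-4-(phenylsulfanyl)cyclohexane-1,3,5-trione
Product: 15 2-benzoyl-6-(3-bromo-3-methylbutyl)-4-[(2E)-3,7-dimethylocta-2,6-dien-1-yl]-6-ethynyl-2-(2-methylbut-3-en-2-yl)-4-(phenylsulfanyl)cyclohexane-1,3,5-trione
Conditions: TMSBr, 2,6-di-tert-butylpyridine, CH2Cl2, −40 to 0 °C; aq. NaHCO3
Reagents that add atoms: bromotrimethylsilane, C[Si](C)(C)Br
Why: Substitution of the tertiary alcohol through its silyl ether by bromide (SN1) under hindered-base buffering should give the tertiary bromide without free HBr, so the trisubstituted alkenes and the alkyne stay intact; the ring ketones are non-enolisable and no stereocentre is touched.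

Step 9
Reactants: 15 2-benzoyl-6-(3-bromo-3-methylbutyl)-4-[(2E)-3,7-dimethylocta-2,6-dien-1-yl]-6-ethynyl-2-(2-methylbut-3-en-2-yl)-4-(phenylsulfanyl)cyclohexane-1,3,5-trione
Product: 16 7-benzoyl-9-[(2E)-3,7-dimethylocta-2,6-dien-1-yl]-2,2-dimethyl-1-methylidene-7-(2-methylbut-3-en-2-yl)-9-(phenylsulfanyl)spiro[4.5]decane-6,8,10-trione (methylidene-bearing C1 cis to the dimethylallyl group)
Conditions: Bu3SnH (1.1 equiv, slow addition), AIBN, PhH, 80 °C
Reagents that add atoms: none
Why: Tin hydride radical cyclisation: bromine abstraction from the tertiary bromide is orders of magnitude faster than attack of the stannyl radical on the α-keto sulfide, the tertiary radical closes 5-exo-dig onto the ethynyl group (Thorpe–Ingold assisted) and the vinyl radical is reduced to the exocyclic methylene; C3 keeps its configuration, so the methylene-bearing carbon stays cis to the dimethylallyl group.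

Step 10
Reactants: 16 7-benzoyl-9-[(2E)-3,7-dimethylocta-2,6-dien-1-yl]-2,2-dimethyl-1-methylidene-7-(2-methylbut-3-en-2-yl)-9-(phenylsulfanyl)spiro[4.5]decane-6,8,10-trione
Product: 17 CNP0168637.1 (the caged trione, target)
Conditions: Bu3SnH (1.3 equiv, syringe pump, 2 mM), AIBN, PhH, 80 °C
Reagents that add atoms: none
Why: Bu3Sn• abstracts the phenylthio group from C5 to give the electrophilic 1,3-dicarbonyl radical, which adds to the terminal vinyl carbon C6; the resulting secondary C7 radical adds to the methylene carbon C10, and the tertiary C11 radical is reduced by the stannane. The closest known reaction type is the tin hydride (or Mn(III)) radical cascade of 2-substituted 1,3-dicarbonyl radicals onto unactivated alkenes, including transannular closures of dearomatised acylphloroglucinols. The six-membered ring C5–C6–C7–C8–C1–C9 closes 6-endo-trig, favoured over 5-exo because the C9 carbonyl lies inside the forming ring and C7 is neopentyl, and the seven-membered ring C7–C10–C11–C3–C2–C1–C8 closes 7-endo-trig because C7 is held endo over C3 in the new bicyclo[3.3.1]nonane and attacks the unsubstituted alkene terminus. C5 and C7 are set by the tether, since both new bonds can form only on the ring face that carries the axial C8 on C1 and the methylene arm on C3, which steps 7 and 9 placed cis. C11 is set by hydrogen-atom transfer to the radical lobe that faces C4, the lobe facing C2 being covered by a methyl group on C8. The step needs cyclisation to outrun reduction of the C5 and C7 radicals, which slow stannane addition at high dilution should secure, and needs C5 to be the only radical precursor, which step 9 secures by consuming the bromide.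

**Compound list**

1 | dimethyl malonate | COC(=O)CC(=O)OC | starting material
2 | prenyl bromide (1-bromo-3-methylbut-2-ene) | CC(C)=CCBr | starting material
3 | dimethyl 2-(3-methylbut-2-en-1-yl)malonate | COC(=O)C(CC=C(C)C)C(=O)OC | intermediate
4 | methyl 6,6-dimethyl-2-oxooxane-3-carboxylate (racemic) | COC(=O)C1CCC(C)(C)OC1=O | intermediate
5 | methyl (3R)-6,6-dimethyl-2-oxo-3-[(trimethylsilyl)ethynyl]oxane-3-carboxylate | C[Si](C)(C)C#C[C@@]1(C(=O)OC)CCC(C)(C)OC1=O | intermediate
6 | 1-phenylbutane-1,3-dione (benzoylacetone) | CC(=O)CC(=O)c1ccccc1 | starting material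
7 | methyl (2S)-2-(3-hydroxy-3-methylbutyl)-3,5,7-trioxo-7-phenyl-2-[(trimethylsilyl)ethynyl]heptanoate (not isolated) | C[Si](C)(C)C#C[C@@](C(=O)CC(=O)CC(=O)c1ccccc1)(C(=O)OC)CCC(C)(C)O | intermediate
8 | (4S)-2-benzoyl-4-ethynyl-3,5-dihydroxy-4-(3-hydroxy-3-methylbutyl)cyclohexa-2,5-dien-1-one | O=C1C=C(O)[C@@](C#C)(CCC(C)(C)O)C(O)=C1C(=O)c1ccccc1 | intermediate
9 | geranyl bromide ((2E)-1-bromo-3,7-dimethylocta-2,6-diene) | CC(C)=CCC/C(C)=C/CBr | starting material
10 | (4S)-2-benzoyl-6-[(2E)-3,7-dimethylocta-2,6-dien-1-yl]-4-ethynyl-3,5-dihydroxy-4-(3-hydroxy-3-methylbutyl)cyclohexa-2,5-dien-1-one | CC(C)=CCC/C(C)=C/CC1=C(O)[C@@](C#C)(CCC(C)(C)O)C(O)=C(C(=O)c2ccccc2)C1=O | intermediate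
11 | 4-benzoyl-2-[(2E)-3,7-dimethylocta-2,6-dien-1-yl]-6-ethynyl-5-hydroxy-6-(3-hydroxy-3-methylbutyl)-2-(phenylsulfanyl)cyclohex-4-ene-1,3-dione; PhS cis to ethynyl | CC(C)=CCC/C(C)=C/C[C@@]1(Sc2ccccc2)C(=O)[C@@](C#C)(CCC(C)(C)O)C(O)=C(C(=O)c2ccccc2)C1=O | intermediate
12 | prenol (3-methylbut-2-en-1-ol) | CC(C)=CCO | starting material
13 | O-prenyl enol ether of 11, drawn as the ring-oxygen regioisomer next to the ethynyl-bearing carbon (not isolated; the other O-regioisomers rearrange to the same product) | CC(C)=CCC/C(C)=C/C[C@@]1(Sc2ccccc2)C(=O)[C@@](C#C)(CCC(C)(C)O)C(OCC=C(C)C)=C(C(=O)c2ccccc2)C1=O | intermediate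
14 | 2-benzoyl-4-[(2E)-3,7-dimethylocta-2,6-dien-1-yl]-6-ethynyl-6-(3-hydroxy-3-methylbutyl)-2-(2-methylbut-3-en-2-yl)-4-(phenylsulfanyl)cyclohexane-1,3,5-trione; dimethylallyl, ethynyl and PhS on one ring face | CC(C)=CCC/C(C)=C/C[C@@]1(Sc2ccccc2)C(=O)[C@@](C#C)(CCC(C)(C)O)C(=O)[C@](C(=O)c2ccccc2)(C(C)(C)C=C)C1=O | intermediate
15 | 2-benzoyl-6-(3-bromo-3-methylbutyl)-4-[(2E)-3,7-dimethylocta-2,6-dien-1-yl]-6-ethynyl-2-(2-methylbut-3-en-2-yl)-4-(phenylsulfanyl)cyclohexane-1,3,5-trione; same relative configuration as 14 | CC(C)=CCC/C(C)=C/C[C@@]1(Sc2ccccc2)C(=O)[C@@](C#C)(CCC(C)(C)Br)C(=O)[C@](C(=O)c2ccccc2)(C(C)(C)C=C)C1=O | intermediate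
16 | 7-benzoyl-9-[(2E)-3,7-dimethylocta-2,6-dien-1-yl]-2,2-dimethyl-1-methylidene-7-(2-methylbut-3-en-2-yl)-9-(phenylsulfanyl)spiro[4.5]decane-6,8,10-trione; C1 of the five-membered ring, the dimethylallyl group and PhS on one face of the trione ring | CC(C)=CCC/C(C)=C/C[C@@]1(Sc2ccccc2)C(=O)[C@]2(C(=C)C(C)(C)CC2)C(=O)[C@](C(=O)c2ccccc2)(C(C)(C)C=C)C1=O | intermediate
17 | CNP0168637.1 | CC(C)=CCC/C(C)=C/C[C@@]12C[C@H]3C[C@@H]4C(C)(C)CC[C@]4(C1=O)C(=O)[C@@](C(=O)c1ccccc1)(C2=O)C3(C)C | target

Total steps: 10. Longest linear sequence: 10 (steps 1–10; compounds 6, 9 and 12 are bought).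

**Steps most likely to fail**

Step 10. The C5 or C7 radical may be reduced by the stannane before it cyclises, because the first closure needs a congested conformer with the C1 and C3 arms syn-axial, or hydrogen may be delivered to the wrong face of C11. The fallback runs the cascade as an iodine atom transfer, with no hydride donor present. From 16, sodium thiophenolate (THF, −78 °C) should remove the phenylthio group by attack at sulfur. The C5 enolate is trapped at once with N-iodosuccinimide, before any [3,3] shift can occur, to give the α-iodo trione 7-benzoyl-9-geranyl-9-iodo-2,2-dimethyl-1-methylidene-7-(2-methylbut-3-en-2-yl)spiro[4.5]decane-6,8,10-trione F1. Et3B/air in benzene at rt should then run the same 6-endo/7-endo sequence as an atom-transfer chain, in which the tertiary C11 radical takes iodine from F1, to give the cage iodide (target with iodine in place of hydrogen at C11) F2. Separate reduction of F2 with Bu3SnH/Et3B at 0 °C delivers hydrogen to the open face and rejoins the route at 17.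

Step 7. Facial control or the branched connectivity may be lost through ionisation and recombination of the prenyl ether, through a reversible [3,3] shift at 90 °C, or through C-alkylation in the Mitsunobu stage. The fallback sets out from 11: rhodium(I)/DPEphos-catalysed branched-selective addition of the acidic C1–H to 3-methylbuta-1,2-diene (DCE, 50 °C) forms the same C1–CMe2 bond irreversibly under near-neutral conditions, with the same steric preference for the ethynyl face, and gives 14 directly. No new compound is made.

Step 3. The chiral ion pair may discriminate the enolate faces of a lactone ester too weakly. The fallback sets out from 4: alkynylation without chiral catalyst (TMS-EBX, tetramethylguanidine, THF) gives racemic methyl 6,6-dimethyl-2-oxo-3-[(trimethylsilyl)ethynyl]oxane-3-carboxylate F3, and preparative chromatography on a chiral stationary phase (SFC) isolates the (R)-enantiomer, rejoining the route at 5.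

Further compounds
F1 | step 10 | 7-benzoyl-9-[(2E)-3,7-dimethylocta-2,6-dien-1-yl]-9-iodo-2,2-dimethyl-1-methylidene-7-(2-methylbut-3-en-2-yl)spiro[4.5]decane-6,8,10-trione | CC(C)=CCC/C(C)=C/CC1(I)C(=O)[C@]2(C(=C)C(C)(C)CC2)C(=O)[C@](C(=O)c2ccccc2)(C(C)(C)C=C)C1=O
F2 | step 10 | cage iodide, target with iodine in place of hydrogen at the cyclopentane CH (C11) | CC(C)=CCC/C(C)=C/C[C@@]12C[C@H]3CC4(I)C(C)(C)CC[C@]4(C1=O)C(=O)[C@@](C(=O)c1ccccc1)(C2=O)C3(C)C
F0 | step 7 | none | none
F3 | step 3 | racemic methyl 6,6-dimethyl-2-oxo-3-[(trimethylsilyl)ethynyl]oxane-3-carboxylate | C[Si](C)(C)C#CC1(C(=O)OC)CCC(C)(C)OC1=O
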